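## Structural features

The target is a flavanone: benzene ring A is fused to a 2,3-dihydro-4H-pyran-4-one (ring C), which carries a para-substituted phenyl ring B at C2. Ring A bears a free hydroxyl at C7, para to the C4 carbonyl, and ring B is capped at O4' by an (E)-geranyl chain with two trisubstituted alkenes. C2 (S) is the only stereocentre; it lies between the ring oxygen O1 and the unsubstituted methylene C3, which is alpha to the C4 ketone, so no neighbouring centre can guide it. Two features are fragile. The C2–O1 bond is beta to the ketone, so an enolate at C3 can expel the ring A phenoxide and reclose without selectivity. The geranyl ether is an allylic aryl ether that does not tolerate strong protic or Lewis acids, electrophilic oxidants, hydrogenation or zerovalent palladium. The real difficulty is to set a lone benzylic C–O stereocentre, whose direct formation by oxa-Michael closure is reversible, with reagents that leave the side chain alone. The key step uses the empty position C3: an oxygen placed there, as part of a trans oxirane across C2 and C3 of the open-chain enone, gives C2 a configurationally stable neighbour. The 2,3-trans preference of ring C then passes that configuration to C2, and the C3–O bond, being alpha to the C4 carbonyl, can later be cut by single-electron reduction.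

## Logic of the disconnections

13 to 12. The ester C–O bond on O7 is the first cut. The phenol must be covered while C3 is acylated and reduced, so the last forward step becomes a simple solvolysis. No skeletal simplification results. The forward step must run close to neutral pH, so that C3 is never deprotonated and ring C never opens.

12 to 11. The C3–H bond is replaced by a C3–O(acyl) bond trans to the aryl group on C2. This is the central simplification: the lone stereocentre gains a neighbour that can carry the stereochemical information. The forward step must break only the C–O bond alpha to the C4 carbonyl by electron transfer, and the resulting enolate must be protonated faster than it expels O1.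

11 to 10. The two O–acyl bonds are cut. One acylation turns the C3 hydroxyl into a leaving group and covers the C7 phenol at the same time. The forward step needs an acylation that does not enolise C3.

10 to 8, through 9. The O1–C2 bond of ring C is cut and C2 is reconnected to the oxygen on C3, giving an oxirane; both ring A oxygens are masked again as acetals. Ring C disappears, and both stereocentres trace back to one epoxide of defined configuration. The forward step requires attack of the ring A phenol at C2 and not C3, trans ring closure, and unmasking by no more than a weak acid. For that last reason the acetals in 8 are derived from acetaldehyde and not from formaldehyde, whose removal needs acid strong enough to add to the side-chain alkenes and cleave the allylic aryl ether.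

8 to 7. Both C–O bonds of the oxirane are cut, which removes all stereochemistry and leaves an E-enone. The forward step needs enantioface selection by a chiral catalyst, a nucleophilic oxidant that spares the isolated alkenes, and base-stable masking of both ring A oxygens.

7 to 2 and 5, through 6. The enone C=C bond (C2–C3 of the target) is cut into a methyl ketone and a non-enolisable aldehyde. This is the convergent cut: ring A with C4 and C3 on one side, ring B with C2 and the side chain on the other. The forward step is a base-mediated aldol condensation that must dehydrate to the E isomer and that only base-stable protecting groups survive.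

5 to 3 and 4. The O–C1 bond of the geranyl ether is cut. Placing the chain at the outset on a compound with a single phenol avoids a late differentiation of O7 and O4', where the more acidic O7 would react first. The forward step must alkylate on oxygen without allylic transposition or change of alkene geometry.

2 to 1. The two acetal C–O bonds are cut, leading to a commercial ketone. The forward step must alkylate the hydrogen-bonded ortho hydroxyl, which calls for the phenoxide and a reactive alpha-chloro ether and not for acid catalysis.

## Other disconnections considered

Alternative 1: The cut goes through C2–C3 and O1–C8a, so ring C is assembled around a ring A still at the dihydro level. In the forward key step a complex of tetravalent titanium, made from Ti(OiPr)4 and one antipode of BINOL, would join the carbonyl of aldehyde 5 to a bis(silyloxy)diene in a hetero-Diels–Alder reaction (or its stepwise Mukaiyama aldol and cyclisation equivalent). After loss of the silanol from C8a the product would be the vinylogous ester A1, (S)-2-[4-(geranyloxy)phenyl]-7-(triisopropylsilyloxy)-2,3,5,6-tetrahydro-4H-chromen-4-one. The diene it needs is the ring A triene A2, 1-[1-(trimethylsilyloxy)vinyl]-2-(trimethylsilyloxy)-4-(triisopropylsilyloxy)cyclohexa-1,3-diene. Dehydrogenation across C5–C6 and desilylation would follow.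
- In its favour: C2 is created directly in a catalytic C–C bond formation with no sacrificial neighbour, the route converges on the same aldehyde 5, and the phenol is released by fluoride and not by acid.
- Against it here: the diene terminus C8a is fully substituted and cross-conjugated with the ring A enol ether, a pattern for which high enantioselectivity with this catalyst type cannot be taken for granted. The late aromatisation of ring A needs an oxidant that must not touch the C2–H/C3–H pair (dehydrogenation there gives the flavone and erases the stereocentre), the allylic aryl ether or the two trisubstituted alkenes.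
- Comparison: on structure the alternative reaches the protected flavanone without a temporary oxygen, which is the cleaner solution. On mechanism the chosen plan has the edge, because its oxidant is nucleophilic and therefore indifferent to the side chain, whereas an aromatising oxidant is not. On step economy the alternative, at roughly six steps against eight, is the better of the two.

Alternative 2: The cut is the aryl ether bond O1–C8a. In the forward key step CuI with 3,4,7,8-tetramethyl-1,10-phenanthroline and Cs2CO3 (an Ullmann-type etherification through monovalent copper) would couple the C2 hydroxyl with an aryl bromide. The product would be the flavan-4-ol A3, (2S,4S)-2-[4-(geranyloxy)phenyl]-7-(methoxymethoxy)chroman-4-ol, formed from the anti-1,3-diol A4, (1S,3S)-1-[2-bromo-4-(methoxymethoxy)phenyl]-3-[4-(geranyloxy)phenyl]propane-1,3-diol. Oxidation at C4 and removal of the O7 group would complete the synthesis.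
- In its favour: the C2–O bond is carried over intact from the carbinol, so the stereocentre is transferred with retention and no ionisable benzylic intermediate intervenes. While C4 is an alcohol, ring C cannot open by a retro-oxa-Michael path. Only the six-membered closure can occur, since the C4 hydroxyl would have to close a four-membered ring.
- Against it here: a second stereocentre at C4 must be built under control only to be destroyed. The secondary benzylic alkoxide may be oxidised or eliminated at the temperature such couplings need. The methoxymethyl group on O7 would finally require a protic acid strong enough to endanger the geranyl ether, so another O7 group would have to be found.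
- Comparison: on structure the alternative carries an extra stereocentre and an extra change of oxidation state, where the chosen plan carries an extra oxygen. On mechanism the alternative is the better one at C2 (retention at an untouched C–O bond instead of ring closure at a cation-prone benzylic carbon) and the equal of the chosen plan in regiochemical security. On step economy the two are about equal, the alternative needing two stereoselective steps where the chosen plan needs one.

Alternative 3: The cut is C3=C4, made at the enol ether oxidation level. In the forward key step the second-generation Grubbs catalyst would join the vinyl group on C2 to the methylene of a silyl enol ether on ring A, releasing a volatile alkene. The product would be the 2H-chromene A5, (S)-4-(tert-butyldimethylsilyloxy)-2-[4-(geranyloxy)phenyl]-7-(triisopropylsilyloxy)-2H-chromene, formed from the diene A6, (S)-1-[4-(geranyloxy)phenyl]allyl 2-[1-(tert-butyldimethylsilyloxy)vinyl]-5-(triisopropylsilyloxy)phenyl ether. Buffered fluoride would then release ketone and phenol together.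
- In its favour: the C4 carbonyl stays masked until the last step, so C2 cannot epimerise by ring opening. The end game after ring closure is a single mild step against three in the chosen plan. The stereocentre could be made by a catalytic asymmetric allylic etherification.
- Against it here: the target's own side chain contains alkenes, and the isopropylidene terminus of the geranyl group is a competent metathesis partner for this catalyst. Truncation or cross-metathesis can therefore compete with a ring closure that is intrinsically slow, because it engages a 1,1-disubstituted, electron-rich silyl enol ether. The stereocentre in A6 is at once benzylic, allylic and para-alkoxy activated, and so open to ionisation or sigmatropic rearrangement on heating.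
- Comparison: on structure the alternative avoids the temporary oxygen and the acyl groups, which is in its favour. On mechanism it is the better plan for protecting C2 from ring opening, but the weaker one in chemoselectivity: the chosen key reagent separates the enone from isolated alkenes by electronic demand, while a metathesis catalyst must separate alkenes of similar kind. On step economy the two are about equal overall, with the shorter end game on the side of the alternative.

Key step: step 4

Remark: the 1-ethoxyethyl acetal carbons in 2, 6, 7 and 8 are stereocentres of no consequence; these compounds are carried as mixtures of epimers, written without configuration at those carbons, and the acetals are gone after step 5.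

## Route

Step 1
Reactants: 1 2,4-dihydroxyacetophenone
Product: 2 1-[2,4-bis(1-ethoxyethoxy)phenyl]ethan-1-one
Conditions: NaH (2.2 equiv), DMF, 0 °C; 1-chloroethyl ethyl ether (2.5 equiv), 0 °C to rt; aqueous NaHCO3 work-up
Reagents that add atoms: 1-chloroethyl ethyl ether, CCOC(C)Cl
Why: O-Alkylation of both sodium phenoxides by an alpha-chloro ether, the same reaction type as methoxymethylation with chloromethyl methyl ether; the phenoxide route is needed because the ortho hydroxyl is hydrogen-bonded to the ketone and inert to acid-catalysed acetal formation. The acetaldehyde-derived acetals are stable to the bases of steps 3 and 4 but should cleave under a far weaker acid than formaldehyde-derived acetals, which is what the geranyl ether requires in step 5.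

Step 2
Reactants: 3 4-hydroxybenzaldehyde; 4 geranyl bromide
Product: 5 4-(geranyloxy)benzaldehyde, in which geranyl is (2E)-3,7-dimethylocta-2,6-dien-1-yl
Conditions: K2CO3, acetone, reflux
Reagents that add atoms: none
Why: Williamson ether synthesis; the phenoxide displaces bromide at the primary allylic carbon in an SN2 manner, so the chain is attached at C1 and the E geometry of the C2=C3 alkene is retained. The single phenol of 3 removes any question of which oxygen is alkylated.

Step 3
Reactants: 2 1-[2,4-bis(1-ethoxyethoxy)phenyl]ethan-1-one; 5 4-(geranyloxy)benzaldehyde
Product: 7 (E)-1-[2,4-bis(1-ethoxyethoxy)phenyl]-3-[4-(geranyloxy)phenyl]prop-2-en-1-one, via β-hydroxy ketone 6 (not isolated)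
Conditions: KOH, EtOH, rt; aqueous NH4Cl work-up
Reagents that add atoms: none
Why: Claisen–Schmidt condensation: the methyl ketone enolate adds to the non-enolisable aldehyde and the aldol adduct loses hydroxide by an E1cB path to the thermodynamically favoured E-enone. The acetals and the allylic ether are inert to hydroxide, and the buffered work-up keeps the acetals intact.

Step 4
Reactants: 7 (E)-1-[2,4-bis(1-ethoxyethoxy)phenyl]-3-[4-(geranyloxy)phenyl]prop-2-en-1-one
Product: 8 (2R,3S)-1-[2,4-bis(1-ethoxyethoxy)phenyl]-2,3-epoxy-3-[4-(geranyloxy)phenyl]propan-1-one (trans oxirane)
Conditions: poly-L-leucine, 30% aqueous H2O2, aqueous NaOH, Bu4NBr (cat.), toluene, rt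
Reagents that add atoms: hydrogen peroxide, OO
Why: Juliá–Colonna epoxidation, the peptide-catalysed form of the Weitz–Scheffer reaction: hydroperoxide anion adds in conjugate fashion to the beta carbon (the later C2), and the enolate carbon (the later C3) then displaces hydroxide from the peroxide oxygen. The oxirane is the only ring formed and it closes in a 3-exo-tet mode. The configuration at the beta carbon is fixed in the addition step by the catalyst: the amide N–H groups at the amino terminus of the poly-L-leucine helix bind the enone carbonyl and the peroxide and expose one enantioface, which by analogy with simple chalcones should give the (2R,3S) oxide. The configuration at the alpha carbon is not chosen independently; bond rotation in the peroxy enolate before closure places aryl and aroyl groups trans, so it follows from the beta centre. Enantioface selection is the first selectivity needed and rests on the catalyst alone, since the acetal carbons are remote and exert no influence. The second is chemoselectivity for the enone over the two trisubstituted alkenes of the geranyl chain, secured by the nucleophilic character of the oxidant, which attacks only the electron-poor conjugated double bond. Both ring A oxygens are capped with base-stable acetals so that no phenoxide can deactivate the enone or divert the reaction along the Algar–Flynn–Oyamada path to flavonol or aurone. The phase-transfer salt is included to raise the rate for this electron-rich, ortho-substituted enone, so that the uncatalysed background reaction stays minor.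

Step 5
Reactants: 8 (2R,3S)-1-[2,4-bis(1-ethoxyethoxy)phenyl]-2,3-epoxy-3-[4-(geranyloxy)phenyl]propan-1-one
Product: 10 (2R,3R)-3,7-dihydroxy-2-[4-(geranyloxy)phenyl]chroman-4-one, via dihydroxyphenyl epoxy ketone 9 (not isolated)
Conditions: pyridinium p-toluenesulfonate (0.2 equiv), MeOH (10 equiv), CH2Cl2, 0 °C to rt; aqueous NaHCO3 work-up
Reagents that add atoms: none
Why: Acid-catalysed transacetalisation to methanol frees both phenols to give 9, whose ortho phenol opens the acid-activated oxirane at the benzylic carbon (6-endo, favoured by the cation-stabilising para-alkoxyphenyl group) with inversion; this is the known acid cyclisation of acetal-protected 2'-hydroxychalcone oxides to trans-dihydroflavonols. C3 keeps its configuration because its C–O bond is never broken and C2 is set trans to it, so any cis isomer, which would later lead to the wrong enantiomer, is a diastereomer that is removed here by chromatography or crystallisation. The weak catalytic acid is far below what would protonate the geranyl alkenes or ionise the allylic aryl ether.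

Step 6
Reactants: 10 (2R,3R)-3,7-dihydroxy-2-[4-(geranyloxy)phenyl]chroman-4-one
Product: 11 (2R,3R)-2-[4-(geranyloxy)phenyl]-4-oxochroman-3,7-diyl diacetate
Conditions: Ac2O, pyridine, DMAP (cat.), CH2Cl2, 0 °C to rt
Reagents that add atoms: acetic anhydride, CC(=O)OC(C)=O
Why: Nucleophile-catalysed O-acylation of the phenol and of the secondary ketol hydroxyl; the C3 acetate becomes the leaving group for step 7 and the C7 acetate covers the phenol. Pyridine is too weak a base to enolise C3, so neither stereocentre should be disturbed.

Step 7
Reactants: 11 (2R,3R)-2-[4-(geranyloxy)phenyl]-4-oxochroman-3,7-diyl diacetate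
Product: 12 (2S)-2-[4-(geranyloxy)phenyl]-4-oxochroman-7-yl acetate
Conditions: SmI2 (2.5 equiv), THF/MeOH, −78 °C; quench at −78 °C with aqueous NH4Cl
Reagents that add atoms: none
Why: Reductive cleavage of an alpha-acyloxy ketone by samarium diiodide: electron transfer to the aryl ketone gives a ketyl, acetate leaves from C3, a second electron gives the samarium enolate, and methanol protonates it at C3. No bond to C2 is touched, so its configuration is retained, and the descriptor changes from R to S only because C3 loses its oxygen. The aryl acetate, the allylic ether and the alkenes should not be reduced at this temperature.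

Step 8
Reactants: 12 (2S)-2-[4-(geranyloxy)phenyl]-4-oxochroman-7-yl acetate
Product: 13 (2S)-2-[4-(geranyloxy)phenyl]-7-hydroxychroman-4-one
Conditions: NH4OAc, MeOH/H2O, rt
Reagents that add atoms: none
Why: Near-neutral methanolysis of an activated aryl acetate, whose leaving phenoxide is stabilised by the para carbonyl. The medium is too weakly basic to deprotonate C3, and because the ring B oxygen is alkylated no quinone methide path for opening ring C exists, so C2 should be retained.

## Compound list

1 | 2,4-dihydroxyacetophenone | CC(=O)c1ccc(O)cc1O | starting material
2 | 1-[2,4-bis(1-ethoxyethoxy)phenyl]ethan-1-one (epimers at the acetal carbons) | CC(=O)c1ccc(OC(C)OCC)cc1OC(C)OCC | intermediate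
3 | 4-hydroxybenzaldehyde | O=Cc1ccc(O)cc1 | starting material
4 | geranyl bromide, (2E)-1-bromo-3,7-dimethylocta-2,6-diene | CC(C)=CCC/C(C)=C/CBr | starting material
5 | 4-(geranyloxy)benzaldehyde, 4-{[(2E)-3,7-dimethylocta-2,6-dien-1-yl]oxy}benzaldehyde | CC(C)=CCC/C(C)=C/COc1ccc(C=O)cc1 | intermediate
6 | 1-[2,4-bis(1-ethoxyethoxy)phenyl]-3-[4-(geranyloxy)phenyl]-3-hydroxypropan-1-one (aldol adduct, both configurations at C3) | CC(C)=CCC/C(C)=C/COc1ccc(C(O)CC(=O)c2ccc(OC(C)OCC)cc2OC(C)OCC)cc1 | intermediate (not isolated)
7 | (E)-1-[2,4-bis(1-ethoxyethoxy)phenyl]-3-[4-(geranyloxy)phenyl]prop-2-en-1-one | CC(C)=CCC/C(C)=C/COc1ccc(/C=C/C(=O)c2ccc(OC(C)OCC)cc2OC(C)OCC)cc1 | intermediate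
8 | (2R,3S)-1-[2,4-bis(1-ethoxyethoxy)phenyl]-2,3-epoxy-3-[4-(geranyloxy)phenyl]propan-1-one (trans oxirane) | CC(C)=CCC/C(C)=C/COc1ccc([C@@H]2O[C@H]2C(=O)c3ccc(OC(C)OCC)cc3OC(C)OCC)cc1 | intermediate
9 | (2R,3S)-1-(2,4-dihydroxyphenyl)-2,3-epoxy-3-[4-(geranyloxy)phenyl]propan-1-one | CC(C)=CCC/C(C)=C/COc1ccc([C@@H]2O[C@H]2C(=O)c3ccc(O)cc3O)cc1 | intermediate (not isolated)
10 | (2R,3R)-3,7-dihydroxy-2-[4-(geranyloxy)phenyl]chroman-4-one (2,3-trans) | CC(C)=CCC/C(C)=C/COc1ccc([C@@H]2[C@@H](O)C(=O)c3ccc(O)cc3O2)cc1 | intermediate
11 | (2R,3R)-2-[4-(geranyloxy)phenyl]-4-oxochroman-3,7-diyl diacetate | CC(C)=CCC/C(C)=C/COc1ccc([C@@H]2[C@@H](OC(C)=O)C(=O)c3ccc(OC(C)=O)cc3O2)cc1 | intermediate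
12 | (2S)-2-[4-(geranyloxy)phenyl]-4-oxochroman-7-yl acetate | CC(C)=CCC/C(C)=C/COc1ccc([C@@H]2CC(=O)c3ccc(OC(C)=O)cc3O2)cc1 | intermediate
13 | (2S)-2-[4-(geranyloxy)phenyl]-7-hydroxychroman-4-one (CNP0302343.1) | CC(C)=CCC/C(C)=C/COc1ccc([C@@H]2CC(=O)c3ccc(O)cc3O2)cc1 | target

## Step count and least certain steps

Total step count: 8. Longest linear sequence: 7 steps (1 to 2, then 7, 8, 10, 11, 12 and 13; the branch from 3 and 4 through 5 is equally long).

Step 4 (key step). The most likely failure is incomplete enantioface selection. Conjugate addition to an electron-rich enone with an ortho substituent on the aroyl ring is slow, so uncatalysed background epoxidation can compete with the peptide-bound pathway. The epimeric acetals also rule out upgrading 8 by crystallisation. The fallback adds a separation of diastereomers to catalyst control and sets out from 10, carrying forward whatever enantiomeric purity step 4 delivers. One equivalent of Ac2O in pyridine at 0 °C should acylate the phenol alone and give (2R,3R)-3-hydroxy-2-[4-(geranyloxy)phenyl]-4-oxochroman-7-yl acetate F1. Esterification of the C3 hydroxyl with (1S,4R)-camphanic chloride (pyridine, DMAP) would give the C3 (1S,4R)-camphanate of F1, (2R,3R)-7-acetoxy-2-[4-(geranyloxy)phenyl]-4-oxochroman-3-yl (1S,4R)-camphanate F2. The ester of the minor enantiomer is a diastereomer and is removed by crystallisation or chromatography. The camphanate is itself an alpha-acyloxy leaving group, so SmI2 under the conditions of step 7 should cleave it, and the fallback returns to the route at 12.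

Step 5. Several processes can divert the ionised epoxide: capture of the benzylic cation by methanol instead of the phenol, a semipinacol-type 1,2-shift of the aroyl group, attack of the phenol at the alpha carbon (5-exo) leading to a benzofuranone, and incomplete trans selectivity. If a stronger acid were needed to drive ring closure, slow damage to the geranyl group would begin. The fallback separates opening from closure by a sulfur relay and sets out from 8. Benzyl mercaptan with the same weak acid in CH2Cl2 containing a little methanol should trap the cation faster than it rearranges, and remove the acetals, giving (2S)-3-(benzylsulfanyl)-1-(2,4-dihydroxyphenyl)-3-[4-(geranyloxy)phenyl]-2-hydroxypropan-1-one F3 (either configuration at C3). AgBF4 in CH2Cl2 at 0 °C with 2,6-di-tert-butylpyridine as acid scavenger would then abstract the thiolate; the regenerated benzylic cation is captured by the ortho phenol trans to the C3 hydroxyl, and the fallback returns at 10.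

Step 7. The samarium enolate can expel the ring oxygen O1 by beta-elimination before it is protonated; ring C would then open to a 2'-hydroxychalcone that is reduced further or recloses without selectivity, so C2 would lose its configuration. Over-reduction of the aryl ketone to pinacol or alcohol is the second hazard. The fallback is a Barton–McCombie deoxygenation, which never forms an enolate, and it sets out from 10. The monoacetate (2R,3R)-3-hydroxy-2-[4-(geranyloxy)phenyl]-4-oxochroman-7-yl acetate F1 is prepared as described for step 4. Phenyl chlorothionoformate (pyridine, DMAP, CH2Cl2) should convert it into (2R,3R)-2-[4-(geranyloxy)phenyl]-4-oxo-3-[(phenoxycarbonothioyl)oxy]chroman-7-yl acetate F4. Bu3SnH with azobisisobutyronitrile in toluene at 80 °C, with the tin hydride kept concentrated so that hydrogen transfer to the C3 radical outruns fragmentation, would give 12, where the fallback returns.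

Step 8. If the medium drifts basic, deprotonation at C3 and E1cB opening of ring C would erode the configuration at C2 in the final product, where it can no longer be corrected by separating diastereomers. The fallback avoids any base at the flavanone stage by using a silyl group on O7, and it sets out from 10. TBSCl and imidazole in DMF at 0 °C should silylate the phenol alone to (2R,3R)-7-(tert-butyldimethylsilyloxy)-3-hydroxy-2-[4-(geranyloxy)phenyl]chroman-4-one F5. Acetylation as in step 6 would give (2R,3R)-7-(tert-butyldimethylsilyloxy)-2-[4-(geranyloxy)phenyl]-4-oxochroman-3-yl acetate F6. SmI2 as in step 7 would give (2S)-7-(tert-butyldimethylsilyloxy)-2-[4-(geranyloxy)phenyl]chroman-4-one F7. KHF2 in MeOH at rt, a weakly acidic fluoride source selective for aryl silyl ethers, would then release the phenol, and the fallback returns at 13.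

## Further compounds

F1 | step 4 | (2R,3R)-3-hydroxy-2-[4-(geranyloxy)phenyl]-4-oxochroman-7-yl acetate | CC(C)=CCC/C(C)=C/COc1ccc([C@@H]2[C@@H](O)C(=O)c3ccc(OC(C)=O)cc3O2)cc1
F2 | step 4 | (2R,3R)-7-acetoxy-2-[4-(geranyloxy)phenyl]-4-oxochroman-3-yl (1S,4R)-4,7,7-trimethyl-3-oxo-2-oxabicyclo[2.2.1]heptane-1-carboxylate | CC(C)=CCC/C(C)=C/COc1ccc([C@@H]2[C@@H](OC(=O)[C@@]34CC[C@@](C)(C(=O)O3)C4(C)C)C(=O)c3ccc(OC(C)=O)cc3O2)cc1
F3 | step 5 | (2S)-3-(benzylsulfanyl)-1-(2,4-dihydroxyphenyl)-3-[4-(geranyloxy)phenyl]-2-hydroxypropan-1-one (either configuration at C3) | CC(C)=CCC/C(C)=C/COc1ccc(C(SCc2ccccc2)[C@@H](O)C(=O)c2ccc(O)cc2O)cc1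
F4 | step 7 | (2R,3R)-2-[4-(geranyloxy)phenyl]-4-oxo-3-[(phenoxycarbonothioyl)oxy]chroman-7-yl acetate | CC(C)=CCC/C(C)=C/COc1ccc([C@@H]2[C@@H](OC(=S)Oc3ccccc3)C(=O)c3ccc(OC(C)=O)cc3O2)cc1
F5 | step 8 | (2R,3R)-7-(tert-butyldimethylsilyloxy)-3-hydroxy-2-[4-(geranyloxy)phenyl]chroman-4-one | CC(C)=CCC/C(C)=C/COc1ccc([C@@H]2[C@@H](O)C(=O)c3ccc(O[Si](C)(C)C(C)(C)C)cc3O2)cc1
F6 | step 8 | (2R,3R)-7-(tert-butyldimethylsilyloxy)-2-[4-(geranyloxy)phenyl]-4-oxochroman-3-yl acetate | CC(C)=CCC/C(C)=C/COc1ccc([C@@H]2[C@@H](OC(C)=O)C(=O)c3ccc(O[Si](C)(C)C(C)(C)C)cc3O2)cc1
F7 | step 8 | (2S)-7-(tert-butyldimethylsilyloxy)-2-[4-(geranyloxy)phenyl]chroman-4-one | CC(C)=CCC/C(C)=C/COc1ccc([C@@H]2CC(=O)c3ccc(O[Si](C)(C)C(C)(C)C)cc3O2)cc1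
A1 | alternative 1 | (S)-2-[4-(geranyloxy)phenyl]-7-(triisopropylsilyloxy)-2,3,5,6-tetrahydro-4H-chromen-4-one | CC(C)=CCC/C(C)=C/COc1ccc([C@@H]2CC(=O)C3=C(C=C(O[Si](C(C)C)(C(C)C)C(C)C)CC3)O2)cc1
A2 | alternative 1 | 1-[1-(trimethylsilyloxy)vinyl]-2-(trimethylsilyloxy)-4-(triisopropylsilyloxy)cyclohexa-1,3-diene | C=C(O[Si](C)(C)C)C1=C(O[Si](C)(C)C)C=C(O[Si](C(C)C)(C(C)C)C(C)C)CC1
A3 | alternative 2 | (2S,4S)-2-[4-(geranyloxy)phenyl]-7-(methoxymethoxy)chroman-4-ol | CC(C)=CCC/C(C)=C/COc1ccc([C@@H]2C[C@H](O)c3ccc(OCOC)cc3O2)cc1
A4 | alternative 2 | (1S,3S)-1-[2-bromo-4-(methoxymethoxy)phenyl]-3-[4-(geranyloxy)phenyl]propane-1,3-diol | CC(C)=CCC/C(C)=C/COc1ccc([C@@H](O)C[C@H](O)c2ccc(OCOC)cc2Br)cc1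
A5 | alternative 3 | (S)-4-(tert-butyldimethylsilyloxy)-2-[4-(geranyloxy)phenyl]-7-(triisopropylsilyloxy)-2H-chromene | CC(C)=CCC/C(C)=C/COc1ccc([C@@H]2C=C(O[Si](C)(C)C(C)(C)C)c3ccc(O[Si](C(C)C)(C(C)C)C(C)C)cc3O2)cc1
A6 | alternative 3 | (S)-1-[4-(geranyloxy)phenyl]allyl 2-[1-(tert-butyldimethylsilyloxy)vinyl]-5-(triisopropylsilyloxy)phenyl ether | CC(C)=CCC/C(C)=C/COc1ccc([C@H](C=C)Oc2cc(O[Si](C(C)C)(C(C)C)C(C)C)ccc2C(=C)O[Si](C)(C)C(C)(C)C)cc1
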